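## Retrosynthetic overview

1. The target comes from the TBS ether of the target by fluoride removal. That ether is assembled by an intramolecular Hiyama-type allylchromium addition (C6–C7 bond). This one step closes the 10-membered carbocycle, sets the trans-fused α-methylene-γ-lactone (C6/C7) after lactonization, and re-forms the C3 bridging hemiketal.
2. The C6 aldehyde is masked as a spiroketal-lactol. It comes from oxidative spiroketalization of a 2,3-disubstituted furan (a latent Z-4-oxo-enal) by the tertiary C10-OH. This is the first ring formed (the THF).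
3. The allylic bromide (C7=C11) comes from a Baylis–Hillman reaction of the C7 aldehyde followed by SN2′ bromination. The aldehyde is unmasked from a dimethyl acetal.
4. The C2/C8/C10 oxygenated triad comes from a proline aldol (C8), a chelation-controlled ketone aldol (C10) and an Evans–Saksena anti reduction (C2).

Assumptions: the hydroxy-aldehyde exists largely as its cyclic lactol but is drawn open. L-Proline gives the (R)-aldol with dimethoxyacetaldehyde, by analogy with α-branched aliphatic aldehydes. The E/Z geometry of the allylic bromide is irrelevant because the allylchromium equilibrates. Simple reagents (TBSCl, LiBr, water) are named with SMILES in the steps; only building blocks and intermediates are numbered.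

## Route

**Step 1**
Reactants: 1 acetone; 2 2,2-dimethoxyacetaldehyde
Product: 3 (4R)-4-hydroxy-5,5-dimethoxypentan-2-one
Conditions: L-proline (30 mol%), acetone/DMSO, rt
Reagents that add atoms: none
Why: This is a direct asymmetric aldol (List–Barbas) through the proline enamine. Enamine attack on the α-branched aldehyde gives the (R)-carbinol (the future C8) and sets the first stereocenter. It delivers C7–C10 and C14 with C7 already masked as an acetal.

**Step 2**
Reactants: 3 (4R)-4-hydroxy-5,5-dimethoxypentan-2-one; 4 2-acetyl-3-methylfuran
Product: 5 (3R,5R)-3,5-dihydroxy-6,6-dimethoxy-3-methyl-1-(3-methylfuran-2-yl)hexan-1-one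
Conditions: 4 (2.2 equiv) + LiHMDS (2.4 equiv), THF, −78 °C; MgBr2·OEt2 (2.5 equiv); then 3, −78 → −30 °C; NH4Cl
Reagents that add atoms: none
Why: This is a ketone aldol (Mg-enolate addition to a methyl ketone). The Mg alkoxide of C8-OH chelates the C10 carbonyl in a six-membered chair-like chelate. The enolate enters axially, syn to H-8, with the C10 methyl and the C8 substituent both equatorial, which gives (10R) as in the target.

**Step 3**
Reactants: 5 the diol-ketone; 6 angelic acid
Product: 7 (2R,4R)-4-hydroxy-1,1-dimethoxy-4-methyl-6-(3-methylfuran-2-yl)-6-oxohexan-2-yl (2Z)-2-methylbut-2-enoate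
Conditions: 6, 2,4,6-Cl3C6H2COCl, Et3N, THF, rt; then 5 and DMAP, toluene, 0 °C → rt
Reagents that add atoms: none (the angeloyl group comes from 6)
Why: Yamaguchi esterification. It acylates the secondary C8-OH selectively over the tertiary C10-OH and retains the Z-alkene geometry of the angelate.

**Step 4**
Reactants: 7 the angelate ketone
Product: 8 (2R,4S,6S)-4,6-dihydroxy-1,1-dimethoxy-4-methyl-6-(3-methylfuran-2-yl)hexan-2-yl (2Z)-2-methylbut-2-enoate
Conditions: Me4N+ BH(OAc)3−, MeCN/AcOH (1:1), −20 °C, 12 h
Reagents that add atoms: none
Why: Evans–Saksena directed reduction. The tertiary C10-OH binds the borohydride and delivers hydride intramolecularly through a chair transition state. This gives the 1,3-anti diol, setting C2 as drawn in the target (S).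

**Step 5**
Reactants: 8 the anti-diol
Product: 9 (2R,4R,6S)-6-[(tert-butyldimethylsilyl)oxy]-4-hydroxy-1,1-dimethoxy-4-methyl-6-(3-methylfuran-2-yl)hexan-2-yl (2Z)-2-methylbut-2-enoate
Conditions: TBSCl, imidazole, DMF, 40 °C, 24 h
Reagents that add atoms: tert-butyldimethylsilyl chloride, C[Si](C)(Cl)C(C)(C)C
Why: Silyl protection of the secondary furfuryl alcohol. The tertiary alcohol is too hindered to react. The protection also prevents Achmatowicz-type oxidation at C2 in step 9.

**Step 6**
Reactants: 9 the C2-TBS ether
Product: 10 (2R,4R,6S)-6-[(tert-butyldimethylsilyl)oxy]-4-hydroxy-4-methyl-6-(3-methylfuran-2-yl)-1-oxohexan-2-yl (2Z)-2-methylbut-2-enoate (drawn as the open aldehyde)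
Conditions: In(OTf)3 (5 mol%), acetone/H2O (95:5), 40 °C
Reagents that add atoms: water, O
Why: Lewis-acid transacetalization/hydrolysis of the dimethyl acetal under near-neutral conditions. The C10-OH assists through a transient 2-methoxy-THF. The TBS ether, angelate and furan are untouched, and the C8 stereocenter is retained.

**Step 7**
Reactants: 10 the hydroxy-aldehyde; 11 methyl acrylate
Product: 12 methyl (4R,6R,8S)-8-[(tert-butyldimethylsilyl)oxy]-3,6-dihydroxy-6-methyl-2-methylidene-8-(3-methylfuran-2-yl)-4-{[(2Z)-2-methylbut-2-enoyl]oxy}octanoate (C3 epimeric mixture)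
Conditions: methyl acrylate (10 equiv), DABCO (0.5 equiv), MeCN, rt, 3 d
Reagents that add atoms: none (the acrylate is reactant 11)
Why: Morita–Baylis–Hillman reaction of the aldehyde (in equilibrium with its lactol) with methyl acrylate. The new C7 carbinol stereocenter is destroyed in step 8, so its configuration is irrelevant.

**Step 8**
Reactants: 12 the Baylis–Hillman adduct
Product: 13 methyl (4R,6R,8S)-2-(bromomethyl)-8-[(tert-butyldimethylsilyl)oxy]-6-hydroxy-6-methyl-4-{[(2Z)-2-methylbut-2-enoyl]oxy}-8-(3-methylfuran-2-yl)oct-2-enoate
Conditions: MsCl, Et3N, CH2Cl2, 0 °C; then LiBr, THF, rt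
Reagents that add atoms: lithium bromide, [Li+].[Br-]
Why: Mesylation followed by bromide SN2′ displacement gives the 2-(bromomethyl)alk-2-enoate, the usual Hiyama allylation precursor. These conditions avoid NBS, which would attack the furan.

**Step 9**
Reactants: 13 the allylic bromide
Product: 14 methyl (4R)-2-(bromomethyl)-5-[(7R,9S)-9-[(tert-butyldimethylsilyl)oxy]-2-hydroxy-4,7-dimethyl-1,6-dioxaspiro[4.4]non-3-en-7-yl]-4-{[(2Z)-2-methylbut-2-enoyl]oxy}pent-2-enoate (spiroketal/lactol epimeric mixture)
Conditions: NBS (1.05 equiv), NaHCO3, THF/H2O (9:1), 0 °C, 30 min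
Reagents that add atoms: water, O
Why: Oxidative furan spiroketalization (Kobayashi/Achmatowicz type). Bromonium formation gives a C3 oxocarbenium that the tertiary C10-OH captures to form the THF. Water traps C6 as the lactol. The Z-enal geometry is fixed in the dihydrofuran ring. The spiro center C3 and the lactol C6 are epimeric mixtures that converge in step 10.

**Step 10**
Reactants: 14 the spiroketal-lactol allylic bromide
Product: 15 TBS ether of the target, (2S)-2-O-TBS-2β-hydroxy-1-desoxyniveusin A
Conditions: CrCl2 (8 equiv), DMF, 0.003 M, 40 °C, substrate added by syringe pump over 8 h; then TsOH·H2O (cat.), CH2Cl2, rt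
Reagents that add atoms: none
Why: Proposed new method: Cr(III) generated in situ opens the spiroketal-lactol to its hydroxy-enal/hemiketal tautomer, so the lactol acts as a latent Z-γ-ketoenal. Cr(II) converts the allylic bromide into an allylchromium. This adds through its γ-carbon C7 to the C6 aldehyde in an anti-selective chair transition state, closing the 10-membered ring and giving trans C6/C7. C8-OAng and the cis-2,5-THF relay the facial sense. The C3 spiroketal epimers interconvert under Lewis acid, so only the bridgeable one reacts (Curtin–Hammett). The γ-hydroxy ester then lactonizes to the trans-fused α-methylene-γ-lactone, and C3 carries the hemiketal OH bridged to C10-O. The closest known reactions are intramolecular Hiyama allylchromium macrocyclizations used for germacranolide lactones and Nozaki–Hiyama–Kishi additions of lactols as aldehyde surrogates.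

**Step 11**
Reactants: 15 the TBS ether
Product: 16 2β-hydroxy-1-desoxyniveusin A (target)
Conditions: HF·pyridine, pyridine/THF, 0 °C → rt, 6 h
Reagents that add atoms: none
Why: Fluoride removal of the secondary TBS ether. The hemiketal, angelate, lactone and exocyclic methylene are stable to buffered HF.

## Compound list
1 | acetone | CC(C)=O | starting material
2 | 2,2-dimethoxyacetaldehyde | COC(OC)C=O | starting material
3 | (4R)-4-hydroxy-5,5-dimethoxypentan-2-one | CC(=O)C[C@@H](O)C(OC)OC | intermediate
4 | 2-acetyl-3-methylfuran | Cc1ccoc1C(C)=O | starting material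
5 | (3R,5R)-3,5-dihydroxy-6,6-dimethoxy-3-methyl-1-(3-methylfuran-2-yl)hexan-1-one | Cc1ccoc1C(=O)C[C@](C)(O)C[C@@H](O)C(OC)OC | intermediate
6 | angelic acid ((2Z)-2-methylbut-2-enoic acid) | C/C=C(/C)C(=O)O | starting material
7 | angelate ketone | Cc1ccoc1C(=O)C[C@](C)(O)C[C@@H](OC(=O)/C(C)=C\C)C(OC)OC | intermediate
8 | anti-diol angelate | Cc1ccoc1[C@@H](O)C[C@](C)(O)C[C@@H](OC(=O)/C(C)=C\C)C(OC)OC | intermediate
9 | C2-TBS ether | Cc1ccoc1[C@@H](O[Si](C)(C)C(C)(C)C)C[C@](C)(O)C[C@@H](OC(=O)/C(C)=C\C)C(OC)OC | intermediate
10 | hydroxy-aldehyde (open form) | Cc1ccoc1[C@@H](O[Si](C)(C)C(C)(C)C)C[C@](C)(O)C[C@@H](OC(=O)/C(C)=C\C)C=O | intermediate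
11 | methyl acrylate | C=CC(=O)OC | starting material
12 | Baylis–Hillman adduct (C7 epimers) | Cc1ccoc1[C@@H](O[Si](C)(C)C(C)(C)C)C[C@](C)(O)C[C@@H](OC(=O)/C(C)=C\C)C(O)C(=C)C(=O)OC | intermediate
13 | allylic bromide | Cc1ccoc1[C@@H](O[Si](C)(C)C(C)(C)C)C[C@](C)(O)C[C@@H](OC(=O)/C(C)=C\C)C=C(CBr)C(=O)OC | intermediate
14 | spiroketal-lactol (C3/C6 epimers) | CC1=CC(O)OC12[C@@H](O[Si](C)(C)C(C)(C)C)C[C@](C)(O2)C[C@@H](OC(=O)/C(C)=C\C)C=C(CBr)C(=O)OC | intermediate
15 | 2-O-TBS target | C=C1C(=O)O[C@@H]2/C=C(/C)[C@]3(O)O[C@](C)(C[C@@H](OC(=O)/C(C)=C\C)[C@@H]12)C[C@@H]3O[Si](C)(C)C(C)(C)C | intermediate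
16 | 2β-hydroxy-1-desoxyniveusin A | C=C1C(=O)O[C@@H]2/C=C(/C)[C@]3(O)O[C@](C)(C[C@@H](OC(=O)/C(C)=C\C)[C@@H]12)C[C@@H]3O | target

## Totals
Total steps: 11. Longest linear sequence: 11 (1 → 3 → 5 → 7 → 8 → 9 → 10 → 12 → 13 → 14 → 15 → 16).

## Three steps most likely to fail
1. **Step 10 (proposed new step): the lactol-masked NHK macrocyclization.** It could give oligomers or a strained 9/10-ring closure, or the lactol may not open under the reaction conditions. Fallback using known chemistry: close the ring differently. Do an intermolecular anti-selective Hiyama allylation of an open Z-enal to build the C6–C7 lactone first. Then close C4=C5 by ring-closing metathesis (Hoveyda–Grubbs II) of an isopropenyl/vinyl diene.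
2. **Step 2: the tertiary aldol with 1,3-chelation control.** It may suffer retro-aldol, proton transfer to the more acidic methyl ketone, or low dr at C10. Fallback: set C10 under catalyst control instead. Protect 3 as its TBS ether and do an HWE with a phosphonoacetate Weinreb amide. Then run a Shi asymmetric epoxidation (organocatalytic), reductive epoxide opening with SmI2, and addition of 2-lithio-3-methylfuran to the Weinreb amide, before continuing from step 4.
3. **Step 6: the acetal hydrolysis.** The α-acyloxy dimethyl acetal is deactivated and must be cleaved without harming the furan or the TBS ether. The resulting α-acyloxy aldehyde is also prone to epimerization and acyl migration in step 7. Fallback: use 2-(TBSO)acetaldehyde in step 1 so C7 is a primary silyl ether. After the later steps, remove it selectively and oxidize with Dess–Martin periodinane to give aldehyde 10.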